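**Strategy**

The γ-lactone (O1–C2–C3–C3a–C7a, benzofuranone numbering) is read as the Baeyer–Villiger image of a cyclobutanone. Deleting O1 makes C3 and C7a enantiotopic α-methylenes of an achiral 3,3-disubstituted cyclobutanone whose C3a carries farnesyl and a 2-oxobut-3-enyl arm. A chiral primary amine then closes the six-membered carbocycle by intramolecular Michael addition of α-carbon C7a to the terminal enone carbon C7: one operation forms the C7–C7a bond, fixes C7a, turns C3a into the quaternary stereocentre and locks the cis ring fusion. Baeyer–Villiger oxygen insertion at C7a and dehydrogenation of the C5 ketone (possible only towards C6=C7) finish the target.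

Key step: step 6

Remark (numbering): atom labels C2–C7a are those of the target (O1, C2, C3, C3a, C4, C5, C6, C7, C7a); farnesyl = (2E,6E)-3,7,11-trimethyldodeca-2,6,10-trien-1-yl.

Remark (catalyst): the sense of induction of the cinchona primary amine in step 6 cannot be predicted with confidence; the pseudo-enantiomer used is the one found to give the (1R,6R) dione.

**Route**

Step 1
Reactants: 1 methyl 3,3-dimethoxycyclobutane-1-carboxylate; 2 (2E,6E)-farnesyl bromide
Product: 3 methyl 1-farnesyl-3,3-dimethoxycyclobutane-1-carboxylate
Conditions: LiN(iPr)2, THF, −78 °C; then 2, −78 °C → 0 °C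
Reagents that add atoms: (2E,6E)-farnesyl bromide (compound 2), CC(C)=CCC/C(C)=C/CC/C(C)=C/CBr
Why: Ester enolate alkylation (SN2 at the primary allylic bromide) should install farnesyl at the only acidic carbon and create the quaternary C3a, which is not yet stereogenic because the cyclobutane keeps a mirror plane; the ketal is inert to the amide base and the E,E geometry is untouched.

Step 2
Reactants: 3 methyl 1-farnesyl-3,3-dimethoxycyclobutane-1-carboxylate
Product: 4 1-farnesyl-3,3-dimethoxycyclobutane-1-carboxylic acid
Conditions: KOH, MeOH–H2O, 65 °C; then 1 M HCl to pH 4, 0 °C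
Reagents that add atoms: potassium hydroxide, [K+].[OH-]
Why: Saponification of the hindered methyl ester with hot hydroxide, to which the dimethyl ketal and the triene are inert; the cold, only mildly acidic work-up should spare the ketal.

Step 3
Reactants: 4 1-farnesyl-3,3-dimethoxycyclobutane-1-carboxylic acid
Product: 6 2-diazo-1-(1-farnesyl-3,3-dimethoxycyclobutyl)ethan-1-one, via acid chloride 5 (not isolated)
Conditions: 1-chloro-N,N,2-trimethylprop-1-en-1-amine, CH2Cl2, 0 °C → rt; then CH2N2, Et3N, Et2O–THF, 0 °C
Reagents that add atoms: diazomethane, C=[N+]=[N-]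
Why: Neutral acid chloride formation with the α-chloroenamine avoids free HCl (ketal, alkenes), and acylation of diazomethane (first stage of the Arndt–Eistert homologation) should give the diazoketone; the quaternary α-carbon rules out ketene formation by the amine base.

Step 4
Reactants: 6 2-diazo-1-(1-farnesyl-3,3-dimethoxycyclobutyl)ethan-1-one
Product: 8 2-(1-farnesyl-3,3-dimethoxycyclobutyl)-N-methoxy-N-methylacetamide, via ketene 7 (not isolated)
Conditions: PhCO2Ag (10 mol %), Et3N, MeNH(OMe)·HCl, THF, −25 °C → rt, dark
Reagents that add atoms: N,O-dimethylhydroxylamine hydrochloride, CNOC.Cl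
Why: Silver-catalysed Wolff rearrangement with 1,2-shift of the cyclobutyl carbon should give the ketene, which the hydroxylamine traps as the Weinreb amide; this moves the carbonyl one carbon away from C3a, as the C4–C5 arm requires.

Step 5
Reactants: 8 2-(1-farnesyl-3,3-dimethoxycyclobutyl)-N-methoxy-N-methylacetamide
Product: 10 3-farnesyl-3-(2-oxobut-3-en-1-yl)cyclobutan-1-one, via enone ketal 9 (not isolated)
Conditions: CH2=CHMgBr, THF, −20 °C → 0 °C; then 1 M aq. HCl, THF, rt
Reagents that add atoms: vinylmagnesium bromide, C=C[Mg]Br; water, O
Why: Grignard addition to the Weinreb amide stops at the chelated tetrahedral intermediate, so a single vinyl group is delivered; the acidic quench releases the enone while the hydroxylamine stays protonated and cannot add back, and the same acid hydrolyses the dimethyl ketal to the cyclobutanone.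

Step 6
Reactants: 10 3-farnesyl-3-(2-oxobut-3-en-1-yl)cyclobutan-1-one
Product: 11 (1R,6R)-1-farnesylbicyclo[4.2.0]octane-3,7-dione
Conditions: 9-amino(9-deoxy)epi-quinine or 9-amino(9-deoxy)epi-quinidine (20 mol %; pseudo-enantiomer chosen for the (1R,6R) product), 2-fluorobenzoic acid (40 mol %), toluene, 25 °C
Reagents that add atoms: none
Why: The primary amine should condense with the strained cyclobutanone to an enamine at one of the two enantiotopic α-methylenes while the protonated quinuclidine hydrogen-bonds the enone carbonyl, and the enamine carbon (C7a) adds to the terminal alkene carbon (C7) before hydrolysis releases the catalyst. The closest known reaction types are the amine-catalysed asymmetric Michael addition of ketones to enones, including intramolecular desymmetrizing cases on prochiral cycloalkanones, and the enamine-based desymmetrization of 3-substituted cyclobutanones by aldol and Michael reactions. The six-membered carbocycle is closed in a 6-(enolexo)-endo-trig mode. The configuration at C7a is set by the catalyst, which chooses the methylene that reacts, and C3a becomes stereogenic in the same event with its relative configuration dictated by the tether, since only the cis-fused bicyclo[4.2.0]octane is geometrically accessible. The step needs selection between the enantiotopic α-CH2 groups; because the enone arm always attacks on its own ring face, the two closures are mirror-image pathways that only the catalyst differentiates, so no size difference between the C3a substituents is required. Attack at C7 is the only closure that gives an unstrained ring, which secures the regiochemistry.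

Step 7
Reactants: 11 (1R,6R)-1-farnesylbicyclo[4.2.0]octane-3,7-dione
Product: 12 (3aR,7aR)-3a-farnesylhexahydro-1-benzofuran-2,5-dione
Conditions: 30% aq. H2O2, NaOH (0.3 equiv), THF–MeOH, 0 °C; 1 M HCl work-up
Reagents that add atoms: hydrogen peroxide, OO
Why: Baeyer–Villiger oxidation with nucleophilic hydroperoxide should be selective for the strained cyclobutanone over the cyclohexanone and does not epoxidize isolated trisubstituted alkenes; the more substituted ring-fusion carbon C7a migrates with retention, so the cis-fused γ-lactone with the (7aR) oxygen results.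

Step 8
Reactants: 12 (3aR,7aR)-3a-farnesylhexahydro-1-benzofuran-2,5-dione
Product: 13 (3aR,7aR)-3a-farnesyl-3,3a,4,7a-tetrahydro-1-benzofuran-2,5-dione (CNP0400313.1)
Conditions: 2-iodoxybenzoic acid (IBX), DMSO–toluene, 65 °C
Reagents that add atoms: none
Why: IBX-mediated α,β-dehydrogenation of the ketone through its enol; C3a bears no hydrogen, so desaturation can only occur between C6 and C7, and the lactone and the isolated alkenes should be inert.

**Compound list**

1 | methyl 3,3-dimethoxycyclobutane-1-carboxylate | COC(=O)C1CC(OC)(OC)C1 | starting material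
2 | (2E,6E)-farnesyl bromide, (2E,6E)-1-bromo-3,7,11-trimethyldodeca-2,6,10-triene | CC(C)=CCC/C(C)=C/CC/C(C)=C/CBr | starting material
3 | methyl 1-farnesyl-3,3-dimethoxycyclobutane-1-carboxylate | CC(C)=CCC/C(C)=C/CC/C(C)=C/CC1(C(=O)OC)CC(OC)(OC)C1 | intermediate
4 | 1-farnesyl-3,3-dimethoxycyclobutane-1-carboxylic acid | CC(C)=CCC/C(C)=C/CC/C(C)=C/CC1(C(=O)O)CC(OC)(OC)C1 | intermediate
5 | 1-farnesyl-3,3-dimethoxycyclobutane-1-carbonyl chloride (not isolated) | CC(C)=CCC/C(C)=C/CC/C(C)=C/CC1(C(=O)Cl)CC(OC)(OC)C1 | intermediate
6 | 2-diazo-1-(1-farnesyl-3,3-dimethoxycyclobutyl)ethan-1-one | CC(C)=CCC/C(C)=C/CC/C(C)=C/CC1(C(=O)C=[N+]=[N-])CC(OC)(OC)C1 | intermediate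
7 | 2-(1-farnesyl-3,3-dimethoxycyclobutyl)ethen-1-one, the ketene (not isolated) | CC(C)=CCC/C(C)=C/CC/C(C)=C/CC1(C=C=O)CC(OC)(OC)C1 | intermediate
8 | 2-(1-farnesyl-3,3-dimethoxycyclobutyl)-N-methoxy-N-methylacetamide | CC(C)=CCC/C(C)=C/CC/C(C)=C/CC1(CC(=O)N(C)OC)CC(OC)(OC)C1 | intermediate
9 | 1-(1-farnesyl-3,3-dimethoxycyclobutyl)but-3-en-2-one (not isolated) | CC(C)=CCC/C(C)=C/CC/C(C)=C/CC1(CC(=O)C=C)CC(OC)(OC)C1 | intermediate
10 | 3-farnesyl-3-(2-oxobut-3-en-1-yl)cyclobutan-1-one | CC(C)=CCC/C(C)=C/CC/C(C)=C/CC1(CC(=O)C=C)CC(=O)C1 | intermediate
11 | (1R,6R)-1-farnesylbicyclo[4.2.0]octane-3,7-dione (cis-fused) | CC(C)=CCC/C(C)=C/CC/C(C)=C/C[C@]12CC(=O)CC[C@H]1C(=O)C2 | intermediate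
12 | (3aR,7aR)-3a-farnesylhexahydro-1-benzofuran-2,5-dione (cis-fused) | CC(C)=CCC/C(C)=C/CC/C(C)=C/C[C@]12CC(=O)CC[C@H]1OC(=O)C2 | intermediate
13 | (3aR,7aR)-3a-[(2E,6E)-3,7,11-trimethyldodeca-2,6,10-trien-1-yl]-3,3a,4,7a-tetrahydro-1-benzofuran-2,5-dione | CC(C)=CCC/C(C)=C/CC/C(C)=C/C[C@]12CC(=O)C=C[C@H]1OC(=O)C2 | target

**Step count and risks**

Total step count: 8. Longest linear sequence: 8 steps (1 → 13).

Steps most likely to fail:

Step 6. The amine may be sequestered by conjugate addition to the vinyl ketone, or discrimination between the two enantiotopic α-methylenes may be low. Slow racemic closure through the enol, including during the acidic deketalization of step 5, could also erode the enantiomeric purity. Fallback (resolution in place of asymmetric catalysis): setting out from 10, closure with pyrrolidine and acetic acid (achiral enamine Michael addition) should give the racemic cis-dione, that is 11 together with its enantiomer (1S,6S)-1-farnesylbicyclo[4.2.0]octane-3,7-dione F1. Separation of the two on a chiral stationary phase (preparative supercritical-fluid chromatography, amylose carbamate phase) comes back to the route at 11.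

Step 7. Under the basic peroxide the 1,5-dicarbonyl array may open by retro-Michael reaction, the methylene carbon C3 may migrate instead of C7a, or the lactone may be hydrolysed and lost on work-up. Fallback (changed order of events and a non-basic oxidant): setting out from 11, dehydrogenation with IBX first should give (1R,6R)-1-farnesylbicyclo[4.2.0]oct-4-ene-3,7-dione F2, in which C7a is allylic and migrates even more readily. Baeyer–Villiger oxidation with Me3SiOOSiMe3 and catalytic Me3SiOTf (CH2Cl2, −78 °C), which leaves enones and isolated alkenes untouched, then comes back to the route at 13.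

Step 8. Conversion may stall, or the hypervalent iodine reagent may oxidize allylic positions of the triene at the temperature needed. Fallback (stepwise, regiodefined dehydrogenation): setting out from 12, kinetic deprotonation at C6 (LiN(SiMe3)2, Me3SiCl, THF, −78 °C; the lactone α-CH2 is less acidic and C4 is neopentyl) should give (3aR,7aR)-3a-farnesyl-5-(trimethylsilyloxy)-3a,4,7,7a-tetrahydro-1-benzofuran-2(3H)-one F3. Saegusa–Ito oxidation (Pd(OAc)2, MeCN, rt) then comes back to the route at 13.

Further compounds
F1 | step 6 | (1S,6S)-1-farnesylbicyclo[4.2.0]octane-3,7-dione (enantiomer of 11) | CC(C)=CCC/C(C)=C/CC/C(C)=C/C[C@@]12CC(=O)CC[C@@H]1C(=O)C2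
F2 | step 7 | (1R,6R)-1-farnesylbicyclo[4.2.0]oct-4-ene-3,7-dione | CC(C)=CCC/C(C)=C/CC/C(C)=C/C[C@]12CC(=O)C=C[C@H]1C(=O)C2
F3 | step 8 | (3aR,7aR)-3a-farnesyl-5-(trimethylsilyloxy)-3a,4,7,7a-tetrahydro-1-benzofuran-2(3H)-one | CC(C)=CCC/C(C)=C/CC/C(C)=C/C[C@]12CC(O[Si](C)(C)C)=CC[C@H]1OC(=O)C2
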